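The cyclohexenone ring carries its amide nitrogen on C2 and its secondary hydroxyl on C5, in a 1,4-relationship across the carbocycle, with the C5–O bond cis to the tertiary C4–O bond. This is the imprint of an N=O unit added across a cyclohexadiene, so the ring is disconnected to an (S)-2-siloxycyclohexa-1,3-diene that already holds the C4 oxygen and the one-carbon arm C1', and to the acylnitroso compound of the complete upper chain. One cycloaddition forms C2–N and C5–O, sets C5 from C4 and delivers the C1 ketone as its enol ether. Reductive N–O cleavage, dehydrogenation to the C2=C3 enamide and growth of the trienamide from C1' finish the synthesis.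

Key step: step 15

Numbering: ring atoms are numbered as in the target (C1 ketone, C2 nitrogen-bearing, C3, C4 tertiary carbinol, C5 secondary carbinol, C6 methylene); C1' is the carbon attached to C4.

Assumption: in step 3 the old-yellow-enzyme homologue that reduces the enone arm leading to the (S)-enone is used.

Remark on configuration: diene 6 (S), hydroxamic acid 14 (R) and cycloadduct 22 (1R,4R,7R) were traced atom by atom to the target (4S,5R in ring numbering, side chain R) and agree with it. The C4 descriptor changes (S in 6, R in 22, S in 34) only because substituent priorities change; the spatial arrangement stays the same.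

Remark on design:
- The C4 oxygen carries TMS, which keeps the attacked face small and is shed together with the enol ether.
- The C1' oxygen carries TBS, which makes the other face large and, being neopentyl-type, outlasts the acid step.
- Two different silyl groups cannot be placed in one operation, so they are introduced in steps 4 and 5.
- After N–O cleavage the cis-4,5-diol is tied up as an acetonide, so that C5–OH is not oxidised in step 20 and no alkoxide sits β to the ketone in step 21.

Step 1
Reactants: 1 4-hydroxybenzyl alcohol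
Product: 2 4-[(tert-butyldimethylsilyloxy)methyl]phenol
Conditions: TBSCl (1.05 equiv), imidazole, DMF, 0 °C
Reagents that add atoms: tert-butyldimethylsilyl chloride, CC(C)(C)[Si](C)(C)Cl
Why: Chemoselective O-silylation, in which the primary aliphatic hydroxyl should react faster than the phenol at 0 °C with only a slight excess of the silyl chloride.

Step 2
Reactants: 2 4-[(tert-butyldimethylsilyloxy)methyl]phenol
Product: 3 4-[(tert-butyldimethylsilyloxy)methyl]-4-hydroxycyclohexa-2,5-dien-1-one
Conditions: PhI(OAc)2, MeCN–H2O (3:1), 0 °C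
Reagents that add atoms: water, O
Why: Hypervalent-iodine oxidative dearomatisation of a para-substituted phenol, in which water captures the phenoxenium-type intermediate at C4 to give the para-quinol, while the silyl ether blocks vinylogous retro-aldol loss of formaldehyde.

Step 3
Reactants: 3 4-[(tert-butyldimethylsilyloxy)methyl]-4-hydroxycyclohexa-2,5-dien-1-one
Product: 4 (S)-4-[(tert-butyldimethylsilyloxy)methyl]-4-hydroxycyclohex-2-en-1-one
Conditions: ene-reductase chosen from a panel for the (S)-enone, NADP+ (cat.), D-glucose, glucose dehydrogenase, KH2PO4/K2HPO4 buffer pH 7, DMSO (5% v/v), 30 °C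
Reagents that add atoms: none
Why: Biocatalytic desymmetrisation by flavin-dependent conjugate reduction of one of the two enantiotopic enone arms of a 4,4-disubstituted cyclohexa-2,5-dienone, in which the chiral active site selects the arm and thereby makes C4 a stereocentre, and the hindered mono-enone should not be reduced further.

Step 4
Reactants: 4 (S)-4-[(tert-butyldimethylsilyloxy)methyl]-4-hydroxycyclohex-2-en-1-one
Product: 5 (S)-4-[(tert-butyldimethylsilyloxy)methyl]-4-(trimethylsilyloxy)cyclohex-2-en-1-one
Conditions: N-(trimethylsilyl)imidazole, CH2Cl2, rt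
Reagents that add atoms: N-(trimethylsilyl)imidazole, C[Si](C)(C)n1ccnc1
Why: Neutral silyl transfer (O-silylation) to the tertiary alcohol, which leaves the enone and the C4 configuration untouched.

Step 5
Reactants: 5 (S)-4-[(tert-butyldimethylsilyloxy)methyl]-4-(trimethylsilyloxy)cyclohex-2-en-1-one
Product: 6 (S)-2-(tert-butyldimethylsilyloxy)-5-[(tert-butyldimethylsilyloxy)methyl]-5-(trimethylsilyloxy)cyclohexa-1,3-diene
Conditions: TBSOTf, Et3N, CH2Cl2, 0 °C
Reagents that add atoms: tert-butyldimethylsilyl trifluoromethanesulfonate, CC(C)(C)[Si](C)(C)OS(=O)(=O)C(F)(F)F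
Why: Soft enolisation with silyl triflate and amine can only take place at C6 of the enone because the γ-carbon is quaternary, so the cross-conjugated 2-siloxy-1,3-diene should form as its isolable TBS enol ether.

Step 6
Reactants: 7 methyl (R)-3-hydroxy-2-methylpropanoate
Product: 8 methyl (R)-2-methyl-3-(trifluoromethanesulfonyloxy)propanoate
Conditions: Tf2O, 2,6-lutidine, CH2Cl2, −78 °C
Reagents that add atoms: trifluoromethanesulfonic anhydride, O=S(=O)(OS(=O)(=O)C(F)(F)F)C(F)(F)F
Why: O-Sulfonylation of the primary alcohol with a hindered base at low temperature, which does not touch the α-stereocentre.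

Step 7
Reactants: 8 methyl (R)-2-methyl-3-(trifluoromethanesulfonyloxy)propanoate
Product: 9 methyl (R)-2-methylhexanoate
Conditions: n-PrMgCl, CuBr·SMe2 (cat.), THF, −78 → −30 °C
Reagents that add atoms: n-propylmagnesium chloride, CCC[Mg]Cl
Why: CuBr-catalysed cross-coupling of a Grignard reagent with a primary alkyl triflate (SN2-type displacement by an organocuprate), which at low temperature should outrun attack on or enolisation of the ester, so the stereocentre, which is not involved, is kept.

Step 8
Reactants: 9 methyl (R)-2-methylhexanoate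
Product: 11 ethyl (R,E)-2,4-dimethyloct-2-enoate, via (R)-2-methylhexanal 10 (not isolated)
Conditions: i-Bu2AlH, CH2Cl2, −78 °C; then Ph3P=C(Me)CO2Et, −78 °C → rt
Reagents that add atoms: ethyl 2-(triphenylphosphoranylidene)propanoate, CCOC(=O)C(C)=P(c1ccccc1)(c1ccccc1)c1ccccc1
Why: Partial ester reduction followed in the same flask by Wittig olefination with a stabilised ylide, which avoids isolating the volatile, epimerisable aldehyde and should give the (E)-trisubstituted enoate as stabilised ylides normally do.

Step 9
Reactants: 11 ethyl (R,E)-2,4-dimethyloct-2-enoate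
Product: 12 (R,E)-2,4-dimethyloct-2-enoic acid
Conditions: LiOH, THF–MeOH–H2O, 40 °C; aq. HCl work-up
Reagents that add atoms: lithium hydroxide, [Li+].[OH-]
Why: Saponification (acyl-oxygen ester hydrolysis), under which the allylic γ-stereocentre is not acidic.

Step 10
Reactants: 12 (R,E)-2,4-dimethyloct-2-enoic acid
Product: 14 (R,E)-N-hydroxy-2,4-dimethyloct-2-enamide, via acyl imidazole 13 (not isolated)
Conditions: CDI, THF, rt; then NH2OH·HCl, rt
Reagents that add atoms: hydroxylamine hydrochloride, Cl.NO
Why: Activation of the acid as its acyl imidazole and N-acylation of hydroxylamine, whose nitrogen is the more nucleophilic atom, should give the hydroxamic acid without conjugate addition to the hindered enoyl unit.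

Step 11
Reactants: 15 methyl sorbate
Product: 16 methyl (2E,4E)-6-bromohexa-2,4-dienoate
Conditions: NBS, (PhCO2)2 (cat.), PhCF3, reflux
Reagents that add atoms: N-bromosuccinimide, O=C1CCC(=O)N1Br
Why: Wohl–Ziegler bromination, in which hydrogen abstraction from the terminal methyl gives an ester-conjugated pentadienyl radical that is brominated at the terminus with the (2E,4E)-diene retained.

Step 12
Reactants: 16 methyl (2E,4E)-6-bromohexa-2,4-dienoate
Product: 17 methyl (2E,4E)-6-(diethoxyphosphoryl)hexa-2,4-dienoate
Conditions: P(OEt)3, 120 °C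
Reagents that add atoms: triethyl phosphite, CCOP(OCC)OCC
Why: Michaelis–Arbuzov reaction of the allylic bromide gives the vinylogous phosphonate.

Step 13
Reactants: 18 cyclopentane-1,3-dione
Product: 19 2-nitrocyclopentane-1,3-dione
Conditions: fuming HNO3, Et2O, 0 °C
Reagents that add atoms: nitric acid, O[N+](=O)[O-]
Why: Electrophilic nitration of the enol of the cyclic 1,3-dione at C2, its only nucleophilic carbon.

Step 14
Reactants: 19 2-nitrocyclopentane-1,3-dione
Product: 20 2-amino-3-hydroxycyclopent-2-en-1-one hydrochloride
Conditions: H2, Pd/C, HCl, MeOH, rt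
Reagents that add atoms: hydrogen chloride, Cl
Why: Catalytic hydrogenation of the nitro group to the amine, which is trapped as its hydrochloride so that the 2-amino-1,3-dione cannot self-condense.

Step 15
Reactants: 6 (S)-2-(tert-butyldimethylsilyloxy)-5-[(tert-butyldimethylsilyloxy)methyl]-5-(trimethylsilyloxy)cyclohexa-1,3-diene; 14 (R,E)-N-hydroxy-2,4-dimethyloct-2-enamide
Product: 22 (2E,4R)-1-[(1R,4R,7R)-5-(tert-butyldimethylsilyloxy)-7-[(tert-butyldimethylsilyloxy)methyl]-7-(trimethylsilyloxy)-2-oxa-3-azabicyclo[2.2.2]oct-5-en-3-yl]-2,4-dimethyloct-2-en-1-one, via acylnitroso compound 21 (not isolated)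
Conditions: Bu4NIO4, CH2Cl2, 0 °C, slow addition of 14 to 6 and the oxidant
Reagents that add atoms: none
Why: Bu4NIO4 oxidises the hydroxamic acid to the transient acylnitroso compound 21, which is captured at once by the electron-rich diene in a concerted but asynchronous hetero-[4+2] cycloaddition, the acylnitroso Diels–Alder reaction that is established for 2-siloxycyclohexa-1,3-dienes. The one ring that closes is the 1,2-oxazine, formed by cycloaddition with N–O as the two-atom bridge of a 2-oxa-3-azabicyclo[2.2.2]oct-5-ene. Regioselectivity is required and is secured electronically, since the enol ether β-carbon (C2) holds the largest HOMO coefficient and bonds to the electrophilic nitrogen, while the unsubstituted oxygen goes to C5 beside the quaternary C4, so that steric demand points the same way. The new stereocentres C2 and C5 are set together by the choice of diene face, which is controlled by C4: attack should occur syn to the small OTMS group and anti to the CH2OTBS arm, as is usual for 5-oxy-5-alkyl cyclohexadienes on both steric and stereoelectronic grounds, and this puts C5–O cis to C4–O. Endo or exo approach is without consequence because nitrogen is not a stereocentre in the product, and slow addition of 14 keeps the acylnitroso concentration low so that ene and nitroso-aldol reactions of the enol ether should not compete.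

Step 16
Reactants: 22 the cycloadduct
Product: 24 (2E,4R)-N-[(1R,4R,5R)-5-[(tert-butyldimethylsilyloxy)methyl]-4,5-dihydroxy-2-oxocyclohexyl]-2,4-dimethyloct-2-enamide, via amido alcohol enol ether 23 (not isolated)
Conditions: Mo(CO)6, MeCN–H2O (15:1), 80 °C; then 0.1 M HCl, THF–H2O, 0 °C, short contact
Reagents that add atoms: none
Why: Reductive N–O cleavage by Mo(CO)6 breaks the weak N–O bond of the N-acyl oxazine without touching the alkenes, and brief dilute acid should then hydrolyse the silyl enol ether and the tertiary TMS ether well before the neopentyl-type primary TBS ether, C4 and C5 being untouched and C2 being destroyed later.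

Step 17
Reactants: 24 the keto diol
Product: 25 the 4,5-O-isopropylidene derivative of 24 (cis-fused 2,2-dimethyl-1,3-dioxolane across C4–O and C5–O)
Conditions: 2-methoxypropene, PPTS (cat.), CH2Cl2, 0 °C
Reagents that add atoms: 2-methoxypropene, COC(C)=C
Why: Acid-catalysed ketalisation of the cis-1,2-diol gives the cis-fused dioxolane, which masks both hydroxyls for the oxidation and olefination steps.

Step 18
Reactants: 25 the acetonide-protected amido ketone
Product: 28 the enamide (2-acylaminocyclohex-2-enone with C2=C3; acetonide and CH2OTBS arm unchanged), via N-chloroamide 26 (not isolated), via N-acylimine 27 (not isolated)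
Conditions: t-BuOCl, CH2Cl2, 0 °C, dark; then DABCO, 0 °C → rt
Reagents that add atoms: none
Why: N-Chlorination of the secondary amide and base-induced dehydrochlorination, the sequence used to make dehydroamino acids, should give the N-acylimine, which tautomerises to the enamide conjugated with the C1 ketone, and since only C3 can supply the proton the double bond must be C2=C3.

Step 19
Reactants: 28 the enamide
Product: 29 the C1' primary alcohol of 28
Conditions: HF·pyridine, pyridine, THF, 0 °C → rt
Reagents that add atoms: none
Why: Fluoride-mediated desilylation under buffered conditions, driven by the strong Si–F bond, frees the primary alcohol and should leave the acetonide and the enamide intact.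

Step 20
Reactants: 29 the primary alcohol
Product: 30 the C1' aldehyde
Conditions: Dess–Martin periodinane, NaHCO3, CH2Cl2, 0 °C → rt
Reagents that add atoms: none
Why: Dess–Martin oxidation converts the primary alcohol into the non-enolisable α-alkoxy aldehyde under buffered, non-basic conditions.

Step 21
Reactants: 30 the C1' aldehyde; 17 methyl (2E,4E)-6-(diethoxyphosphoryl)hexa-2,4-dienoate
Product: 31 the methyl (1'E,3'E,5'E)-trienoate
Conditions: 17 (2.5 equiv), LiN(SiMe3)2 (2.4 equiv), THF, −78 °C; then 30, −78 → 0 °C
Reagents that add atoms: none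
Why: Vinylogous Horner–Wadsworth–Emmons olefination, in which one equivalent of the stabilised phosphonate anion deprotonates the enamide N–H and thereby shields the enone from enolisation, while a further equivalent adds to the hindered non-enolisable aldehyde and should give the new alkene with (E)-geometry.

Step 22
Reactants: 31 the methyl trienoate
Product: 32 the trienoic acid
Conditions: Me3SnOH, ClCH2CH2Cl, 70 °C; dilute HCl wash
Reagents that add atoms: trimethyltin hydroxide, C[Sn](C)(C)O
Why: Me3SnOH-mediated methyl ester hydrolysis is a nearly neutral alternative to saponification and should spare the β-alkoxy ketone, the enamide and the acetonide.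

Step 23
Reactants: 32 the trienoic acid; 20 2-amino-3-hydroxycyclopent-2-en-1-one hydrochloride
Product: 33 the 4,5-O-isopropylidene derivative of the target
Conditions: EDC·HCl, HOBt, Et3N, DMF, 0 °C → rt
Reagents that add atoms: none
Why: Carbodiimide/HOBt amide coupling, in which the amine set free from its hydrochloride is acylated at nitrogen and any enol ester formed should rearrange by O-to-N acyl transfer.

Step 24
Reactants: 33 the acetonide-protected target
Product: 34 (2E,4R)-N-[(3S,4R)-3,4-dihydroxy-3-[(1E,3E,5E)-7-[(2-hydroxy-5-oxocyclopent-1-en-1-yl)amino]-7-oxohepta-1,3,5-trien-1-yl]-6-oxocyclohex-1-en-1-yl]-2,4-dimethyloct-2-enamide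
Conditions: AcOH–THF–H2O (3:1:1), 40 °C
Reagents that add atoms: none
Why: Acid-catalysed acetal hydrolysis releases the cis-diol under mild aqueous acetic acid, to which the 2-amidoenone, the trienamide and the tertiary alcohol flanked by electron-poor π-systems should be stable.

Compound list

1 | 4-hydroxybenzyl alcohol | OCc1ccc(O)cc1 | starting material
2 | 4-[(tert-butyldimethylsilyloxy)methyl]phenol | CC(C)(C)[Si](C)(C)OCc1ccc(O)cc1 | intermediate
3 | 4-[(tert-butyldimethylsilyloxy)methyl]-4-hydroxycyclohexa-2,5-dien-1-one (achiral quinol) | O=C1C=CC(O)(CO[Si](C)(C)C(C)(C)C)C=C1 | intermediate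
4 | (S)-4-[(tert-butyldimethylsilyloxy)methyl]-4-hydroxycyclohex-2-en-1-one | O=C1C=C[C@](O)(CO[Si](C)(C)C(C)(C)C)CC1 | intermediate
5 | (S)-4-[(tert-butyldimethylsilyloxy)methyl]-4-(trimethylsilyloxy)cyclohex-2-en-1-one | O=C1C=C[C@](O[Si](C)(C)C)(CO[Si](C)(C)C(C)(C)C)CC1 | intermediate
6 | (S)-2-(tert-butyldimethylsilyloxy)-5-[(tert-butyldimethylsilyloxy)methyl]-5-(trimethylsilyloxy)cyclohexa-1,3-diene | C1(O[Si](C)(C)C(C)(C)C)=CC[C@@](O[Si](C)(C)C)(CO[Si](C)(C)C(C)(C)C)C=C1 | intermediate
7 | methyl (R)-3-hydroxy-2-methylpropanoate | COC(=O)[C@H](C)CO | starting material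
8 | methyl (R)-2-methyl-3-(trifluoromethanesulfonyloxy)propanoate | COC(=O)[C@H](C)COS(=O)(=O)C(F)(F)F | intermediate
9 | methyl (R)-2-methylhexanoate | CCCC[C@@H](C)C(=O)OC | intermediate
10 | (R)-2-methylhexanal | CCCC[C@@H](C)C=O | intermediate (not isolated)
11 | ethyl (R,E)-2,4-dimethyloct-2-enoate | CCCC[C@@H](C)/C=C(\C)C(=O)OCC | intermediate
12 | (R,E)-2,4-dimethyloct-2-enoic acid | CCCC[C@@H](C)/C=C(\C)C(=O)O | intermediate
13 | (R,E)-1-(imidazol-1-yl)-2,4-dimethyloct-2-en-1-one (acyl imidazole) | CCCC[C@@H](C)/C=C(\C)C(=O)n1ccnc1 | intermediate (not isolated)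
14 | (R,E)-N-hydroxy-2,4-dimethyloct-2-enamide | CCCC[C@@H](C)/C=C(\C)C(=O)NO | intermediate
15 | methyl sorbate, methyl (2E,4E)-hexa-2,4-dienoate | C/C=C/C=C/C(=O)OC | starting material
16 | methyl (2E,4E)-6-bromohexa-2,4-dienoate | BrC/C=C/C=C/C(=O)OC | intermediate
17 | methyl (2E,4E)-6-(diethoxyphosphoryl)hexa-2,4-dienoate | CCOP(=O)(OCC)C/C=C/C=C/C(=O)OC | intermediate
18 | cyclopentane-1,3-dione | O=C1CCC(=O)C1 | starting material
19 | 2-nitrocyclopentane-1,3-dione | O=C1CCC(=O)C1[N+](=O)[O-] | intermediate
20 | 2-amino-3-hydroxycyclopent-2-en-1-one hydrochloride | NC1=C(O)CCC1=O.Cl | intermediate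
21 | (R,E)-2,4-dimethyl-1-nitrosooct-2-en-1-one (acylnitroso compound) | CCCC[C@@H](C)/C=C(\C)C(=O)N=O | intermediate (not isolated)
22 | (2E,4R)-1-[(1R,4R,7R)-5-(tert-butyldimethylsilyloxy)-7-[(tert-butyldimethylsilyloxy)methyl]-7-(trimethylsilyloxy)-2-oxa-3-azabicyclo[2.2.2]oct-5-en-3-yl]-2,4-dimethyloct-2-en-1-one; N–O bridge syn to OTMS, anti to CH2OTBS | CCCC[C@@H](C)/C=C(\C)C(=O)N1O[C@@H]2C=C(O[Si](C)(C)C(C)(C)C)[C@H]1C[C@@]2(O[Si](C)(C)C)CO[Si](C)(C)C(C)(C)C | intermediate
23 | N–O-cleaved cycloadduct: C2 amide and C5 alcohol on the C1(OTBS)=C6 enol ether; C2–N, C5–OH and C4–OTMS on one ring face, CH2OTBS on the other | CCCC[C@@H](C)/C=C(\C)C(=O)N[C@@H]1C[C@@](O[Si](C)(C)C)(CO[Si](C)(C)C(C)(C)C)[C@H](O)C=C1O[Si](C)(C)C(C)(C)C | intermediate (not isolated)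
24 | (2E,4R)-N-[(1R,4R,5R)-5-[(tert-butyldimethylsilyloxy)methyl]-4,5-dihydroxy-2-oxocyclohexyl]-2,4-dimethyloct-2-enamide (keto diol; C4–OH and C5–OH cis) | CCCC[C@@H](C)/C=C(\C)C(=O)N[C@@H]1C[C@@](O)(CO[Si](C)(C)C(C)(C)C)[C@H](O)CC1=O | intermediate
25 | 4,5-O-isopropylidene derivative of 24 (cis-fused acetonide) | CCCC[C@@H](C)/C=C(\C)C(=O)N[C@@H]1C[C@]3(CO[Si](C)(C)C(C)(C)C)OC(C)(C)O[C@@H]3CC1=O | intermediate
26 | N-chloroamide of 25 | CCCC[C@@H](C)/C=C(\C)C(=O)N(Cl)[C@@H]1C[C@]3(CO[Si](C)(C)C(C)(C)C)OC(C)(C)O[C@@H]3CC1=O | intermediate (not isolated)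
27 | N-acylimine (C2=N) from 26 | CCCC[C@@H](C)/C=C(\C)C(=O)N=C1C[C@]3(CO[Si](C)(C)C(C)(C)C)OC(C)(C)O[C@@H]3CC1=O | intermediate (not isolated)
28 | enamide: 2-acylaminocyclohex-2-enone (C2=C3) with 4,5-O-isopropylidene and C4 CH2OTBS; C4, C5 as in the target | CCCC[C@@H](C)/C=C(\C)C(=O)NC1=C[C@]3(CO[Si](C)(C)C(C)(C)C)OC(C)(C)O[C@@H]3CC1=O | intermediate
29 | C1' primary alcohol of 28 | CCCC[C@@H](C)/C=C(\C)C(=O)NC1=C[C@]3(CO)OC(C)(C)O[C@@H]3CC1=O | intermediate
30 | C1' aldehyde | CCCC[C@@H](C)/C=C(\C)C(=O)NC1=C[C@]3(C=O)OC(C)(C)O[C@@H]3CC1=O | intermediate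
31 | methyl (1'E,3'E,5'E)-trienoate (acetonide-protected) | CCCC[C@@H](C)/C=C(\C)C(=O)NC1=C[C@]3(/C=C/C=C/C=C/C(=O)OC)OC(C)(C)O[C@@H]3CC1=O | intermediate
32 | (1'E,3'E,5'E)-trienoic acid (acetonide-protected) | CCCC[C@@H](C)/C=C(\C)C(=O)NC1=C[C@]3(/C=C/C=C/C=C/C(=O)O)OC(C)(C)O[C@@H]3CC1=O | intermediate
33 | 4,5-O-isopropylidene derivative of the target | CCCC[C@@H](C)/C=C(\C)C(=O)NC1=C[C@]3(/C=C/C=C/C=C/C(=O)NC2=C(O)CCC2=O)OC(C)(C)O[C@@H]3CC1=O | intermediate
34 | (2E,4R)-N-[(3S,4R)-3,4-dihydroxy-3-[(1E,3E,5E)-7-[(2-hydroxy-5-oxocyclopent-1-en-1-yl)amino]-7-oxohepta-1,3,5-trien-1-yl]-6-oxocyclohex-1-en-1-yl]-2,4-dimethyloct-2-enamide (CNP0154433.2) | CCCC[C@@H](C)/C=C(\C)C(=O)NC1=C[C@@](O)(/C=C/C=C/C=C/C(=O)NC2=C(O)CCC2=O)[C@H](O)CC1=O | target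

Total step count: 24. Longest linear sequence: 15 steps (steps 1–5, then 15–24; the arm through steps 6–10 is equally long).

Steps most likely to fail

Step 15. The two diene faces may be discriminated too weakly, with attack syn to the CH2OTBS arm competing, or the acylnitroso compound may be lost to ene and nitroso-aldol reactions of the enol ether. The fallback gives up the cycloaddition and makes the two heteroatom bonds one after the other, setting out from quinol 3 and acid 12. Phenylboronic acid with a bifunctional chiral amine–thiourea catalyst should deliver a boron-bound hydroxide intramolecularly to one enone arm (tethered oxa-Michael addition). The cis-fused phenylboronate F1 then carries C5–O cis to C4–O by construction, and the catalyst selects the arm. Exchange with pinacol releases the cis-diol enone F2, and 2-methoxypropene/PPTS gives the acetonide F3. I2/pyridine iodinates the enone at C2 to the 2-iodoenone F4. CuI/N,N'-dimethylethylenediamine/K2CO3 then couples F4 with (R,E)-2,4-dimethyloct-2-enamide F5, made from 12 through 13 and NH3. This amidation gives enamide 28, where the route is rejoined before step 19.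

Step 3. The enzyme may distinguish the two enone arms of this particular quinol poorly, or reduce the product further. The fallback desymmetrises by enantioselective deprotonation instead of reduction and sets out from 3. Hydrogenation of both alkenes (H2, Rh/Al2O3, EtOAc) gives the achiral 4-[(tert-butyldimethylsilyloxy)methyl]-4-hydroxycyclohexanone F6, and N-(trimethylsilyl)imidazole gives its TMS ether F7. The C2-symmetric lithium bis(1-phenylethyl)amide (enantiomer as needed for the (S) series) with LiCl and TMSCl as internal quench (THF, −78 °C) should give the silyl enol ether F8. Saegusa–Ito oxidation with Pd(OAc)2 in MeCN returns to enone 5, where the route is rejoined before step 5.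

Step 18. Chlorination may occur at carbon (C6) instead of nitrogen, or the base may trigger β-elimination of the C5 oxygen during dehydrochlorination. The fallback introduces the C2=C3 double bond through an enol silane and sets out from 25. TMSOTf/Et3N under equilibrating conditions should enolise towards the amide-bearing carbon and give the C1=C2 silyl enol ether F9. Saegusa–Ito oxidation with Pd(OAc)2 in MeCN then gives enamide 28, where the route is rejoined before step 19.

Further compounds

F1 | step 15 | cis-fused phenylboronate of the 4,5-diol enone (2-phenyl-1,3,2-dioxaborolane across C4–O and C5–O) | O=C1C=C[C@]3(CO[Si](C)(C)C(C)(C)C)OB(c2ccccc2)O[C@@H]3C1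
F2 | step 15 | cis-4,5-dihydroxy-4-[(tert-butyldimethylsilyloxy)methyl]cyclohex-2-en-1-one, configuration as in the target | O=C1C=C[C@@](O)(CO[Si](C)(C)C(C)(C)C)[C@H](O)C1
F3 | step 15 | 4,5-O-isopropylidene derivative of F2 | O=C1C=C[C@]3(CO[Si](C)(C)C(C)(C)C)OC(C)(C)O[C@@H]3C1
F4 | step 15 | 2-iodo derivative of F3 (2-iodoenone) | O=C1C(I)=C[C@]3(CO[Si](C)(C)C(C)(C)C)OC(C)(C)O[C@@H]3C1
F5 | step 15 | (R,E)-2,4-dimethyloct-2-enamide | CCCC[C@@H](C)/C=C(\C)C(N)=O
F6 | step 3 | 4-[(tert-butyldimethylsilyloxy)methyl]-4-hydroxycyclohexan-1-one | O=C1CCC(O)(CO[Si](C)(C)C(C)(C)C)CC1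
F7 | step 3 | 4-[(tert-butyldimethylsilyloxy)methyl]-4-(trimethylsilyloxy)cyclohexan-1-one | O=C1CCC(O[Si](C)(C)C)(CO[Si](C)(C)C(C)(C)C)CC1
F8 | step 3 | (S)-4-[(tert-butyldimethylsilyloxy)methyl]-1,4-bis(trimethylsilyloxy)cyclohex-1-ene | C[Si](C)(C)OC1=CC[C@](O[Si](C)(C)C)(CO[Si](C)(C)C(C)(C)C)CC1
F9 | step 18 | C1=C2 trimethylsilyl enol ether of 25 | CCCC[C@@H](C)/C=C(\C)C(=O)NC1=C(O[Si](C)(C)C)C[C@H]2OC(C)(C)O[C@@]2(CO[Si](C)(C)C(C)(C)C)C1
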